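## The problem

The target 16 is a tribrominated diphenyl ether in which ring A (C1 bridge oxygen, C2 OMe, C3 Br, C5 Br) and ring B (C1' bridge oxygen, C4' Br, C6' OH) are joined only through the C1–O–C1' bridge, each ring carrying a second oxygen ortho to it. There is no stereocentre, so the whole difficulty is constitutional: three bromines and two differentiated oxygens, one methylated and one free, must sit at exact positions. On ring A both bromines are ortho and para to the methoxy oxygen and not to the bridge oxygen, and on ring B the single bromine is para to the bridge oxygen and meta to the free hydroxyl, the opposite of what bromination of a free 2-aryloxyphenol would give. Forming the bridge by copper- or palladium-mediated coupling is awkward, because either partner would carry C–Br bonds that compete with the intended halide, and ortho-oxygenated partners couple slowly. The aryl bromides also exclude organolithium reagents, dissolving metals, hydrogenolysis and amide bases that generate arynes, and the methyl ether must survive whatever frees the ring B hydroxyl. The enabling feature is ring B itself: C6'(O)–C5'(H)–C4'(Br)–C3'(H) has the substitution of C3–C6 of a 3-acyloxy-5-bromo-2-pyrone, and C1'(OAr)–C2'(H) is an aryloxyacetylene that can already carry ring A on its oxygen. Ring B can therefore be built by cycloaddition with the diaryl ether oxygen in place from the start.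

## Retrosynthesis

**16 from 15.** The last cut is the acyl C–O bond of a pivalate on the ring B oxygen. An ester is preferred to a second methyl or a benzyl ether because its removal by mild methanolysis touches neither the ring A methyl ether nor the three C–Br bonds. The same acyloxy group also serves the pyrone chemistry further back. The forward step only has to be a clean transesterification.

**15 from 13 and 9.** Ring B is cut at C6'–C1' and C3'–C2'. This gives the pyrone 13 (C3–C6 become C6'–C3') and the aryl ethynyl ether 9 (its two alkyne carbons become C1' and C2'); the bridged lactone 14 connects them and aromatises by decarboxylation. The neighbouring cut, the C1–O or C1'–O bond of the bridge, would require an aryl halide coupling in the presence of other C–Br bonds. Here the bridge oxygen enters attached to ring A, and the bromine and the oxygen of ring B are fixed by where they sit on the pyrone. The precursors are a monocyclic lactone and a phenol-derived alkyne. The forward reaction must give a single orientation of addition, and the alkyne must survive heating.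

**9 from 8, and 8 from 6 through 7.** The triple bond is taken back to the (Z)-bromovinyl ether 8 and then, through the dibromide 7, to the vinyl ether 6. No skeletal bond is cut; two C–Br/C–H pairs are restored. These two dehydrobrominations need only bromine, an amidine and an alkoxide, whereas routes to ynol ethers that pass through halogen–metal exchange are closed because they would also exchange the ring bromines. The forward steps must leave the deactivated ring A untouched and give mostly the Z isomer, whose H and Br are anti for the final elimination.

**6 from 4 and 5.** The O–vinyl bond is cut to the phenol 4 and vinyl acetate 5. A vinyl transfer from an enol ester is preferred to a copper-mediated vinylation, which would meet the ring bromines. The precursor is a simple trisubstituted phenol, and the forward reaction has to tolerate an electron-poor, ortho-substituted phenol.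

**4 from 2 through 3.** The phenolic C–O bond of 4 is traced to the formyl carbon of aldehyde 2 by Baeyer–Villiger oxidation through the formate 3. This is chosen over bromination of a 2-methoxyphenol, which would place the bromines ortho and para to the free hydroxyl instead of the methoxy group. The forward oxidation needs aryl rather than hydride migration.

**2 from 1.** The O–CH3 bond is cut to the salicylaldehyde 1, in which both bromines already stand ortho and para to the oxygen that becomes OMe. The forward step is a plain O-alkylation.

**13 from 11 through 12.** The C5–Br bond is cut back to the unbrominated pivalate 11. With C3 blocked, the ring oxygen makes C5 the site of bromine addition–elimination through the dibromide 12. The forward reaction must spare the enol ester and the C3=C4 bond.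

**11 from 10.** The acyl C–O bond is cut to the hydroxypyrone 10. Acylating before bromination removes the enol character that would direct electrophiles to C4 and C6, and the ester is the protecting group that is removed in the last step.

## Roads not taken

Alternative 1: Ring A is cut at two C–C bonds so that three of its carbons come from an aryloxyacetone and three from a brominated dialdehyde. Forward, 1-[2-(benzyloxy)-4-bromophenoxy]propan-2-one A1 would condense twice with bromomalonaldehyde A2 under base. The methyl and OCH2 carbons of A1 would each attack one formyl group of A2 and, after loss of two molecules of water, ring A would be closed as 2-[2-(benzyloxy)-4-bromophenoxy]-4-bromophenol A3.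

- Merits: every intermediate is an ordinary, stable compound. The bridge oxygen is again carried in and not made by coupling. One ring A bromine arrives by construction.
- Weak points: A3 is still three steps from 16 (ortho-bromination of the new phenol, O-methylation, removal of the benzyl group by a Lewis acid because hydrogenolysis would strip bromine). The late bromination must discriminate between the free phenol ring and the benzyloxy-activated ring B. A2 is itself an alpha-halo carbonyl compound that enolates can attack at bromine or carbon, and the two enolisable sites of A1 must each react once and in the right sense.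
- Comparison: the step count is similar, and the end game of this road is more conventional than the handling of ynol ether 9. The chosen plan sets against it a key step with closer relatives (pyrone plus alkyne to arene), all three bromines and both oxygens fixed before ring B is formed, and no late electrophilic substitution.

Alternative 2: Ring B is cut at C1'–C2' and C5'–C6' and assembled at the cyclohexane-1,3-dione oxidation level. Forward, dimethyl 2-(3,5-dibromo-2-methoxyphenoxy)malonate A4 would be deprotonated and added in Michael fashion to but-3-en-2-one A5. The methyl ketone of the adduct would then cyclise as its enolate onto one ester group, closing methyl 1-(3,5-dibromo-2-methoxyphenoxy)-2,4-dioxocyclohexane-1-carboxylate A6 as a racemate.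

- Merits: Michael addition and Claisen ring closure are among the most reliable C–C bond formations. A5 is a cheap bulk reagent, A4 would come from the same phenol 4, and nothing heat-sensitive is involved.
- Weak points: A6 is far from ring B. The ester must be removed, the C4' carbonyl oxygen (and not the C6' one) must be replaced by bromine, and the ring must then be dehydrogenated without losing the vinylic bromine or the alpha-aryloxy group. That is at least three further steps with two selectivity questions, and the overall route is longer than the chosen one.
- Comparison: this road is more robust in its bond-forming step. The chosen plan sets against it that ring B is aromatic and correctly substituted as soon as the ring has closed, with one deprotection left.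

Alternative 3: No ring is cut. All three C–Br bonds are disconnected at once from a diaryl ether whose two oxygens are differentiated by one acyl group. Forward, 2,2'-oxydiphenol A7 would be mono-acylated to 2-(2-hydroxyphenoxy)phenyl pivalate A8. Three equivalents of an electrophilic bromine source would then give 5-bromo-2-(3,5-dibromo-2-hydroxyphenoxy)phenyl pivalate A9 in one operation, and methylation and ester cleavage would finish the synthesis.

- Merits: about four steps from a symmetric diol, textbook reactions only, and directing effects that point the right way (ortho and para to the free hydroxyl on ring A, para to the bridge oxygen on the acylated ring).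
- Weak points: the third bromination of A8 must occur on a ring deactivated by the acyloxy group, whose bridge oxygen is shared with an increasingly electron-poor dibromophenol. Over-bromination of ring A and ortho attack on ring B would give isomers that are hard to separate in this compound class. The pivaloyl group of A9 can migrate between the two phenolic oxygens under the basic methylation, which would put the methyl group on the wrong ring and give an isomer of the same mass. The mono-acylation of A7 is statistical.
- Comparison: in step economy and in reliance on known chemistry this road is better than the chosen one. The chosen plan sets against it positional certainty: each bromine and each oxygen is placed by the structure of a building block and not by relative rates of substitution, and the two rings can be varied independently.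

Key step: step 8

Assumption: 3-hydroxy-2H-pyran-2-one 10 is taken as a purchasable compound, and the transient intermediates 7, 12 and 14 are racemic, which is without consequence for the achiral target.

## Route

Step 1
Reactants: 1 3,5-dibromosalicylaldehyde (3,5-dibromo-2-hydroxybenzaldehyde)
Product: 2 3,5-dibromo-2-methoxybenzaldehyde
Conditions: MeI, K2CO3, DMF, 25 °C
Reagents that add atoms: iodomethane, CI
Why: Williamson O-methylation; the phenol is acidified by two bromines and the ortho formyl group, so carbonate deprotonates it fully and the phenoxide is alkylated on oxygen.

Step 2
Reactants: 2 3,5-dibromo-2-methoxybenzaldehyde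
Product: 4 3,5-dibromo-2-methoxyphenol, via aryl formate 3 (not isolated)
Conditions: mCPBA, CH2Cl2, 40 °C; aq. NaHCO3 wash; then K2CO3, MeOH, 25 °C
Reagents that add atoms: 3-chloroperoxybenzoic acid (mCPBA), OOC(=O)c1cccc(Cl)c1
Why: Baeyer–Villiger oxidation of an ortho-alkoxybenzaldehyde, in which the aryl group carrying the ortho oxygen donor migrates in preference to hydride; the resulting formate 3 is cleaved by mild methanolysis, and the aryl bromides and the methyl ether are inert to both stages.

Step 3
Reactants: 4 3,5-dibromo-2-methoxyphenol; 5 vinyl acetate
Product: 6 1,5-dibromo-3-(ethenyloxy)-2-methoxybenzene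
Conditions: [Ir(cod)Cl]2 (2 mol%), Na2CO3, toluene, 100 °C
Reagents that add atoms: none
Why: Iridium-catalysed transvinylation of a phenol with vinyl acetate (addition of the phenoxide to the coordinated vinyl ester, then loss of acetate), an established route to aryl vinyl ethers; the aryl C–Br bonds are not expected to add to the monovalent iridium catalyst under these conditions.

Step 4
Reactants: 6 1,5-dibromo-3-(ethenyloxy)-2-methoxybenzene
Product: 8 1,5-dibromo-3-{[(Z)-2-bromoethenyl]oxy}-2-methoxybenzene, via dibromoethyl ether 7 (not isolated)
Conditions: Br2, CH2Cl2, −78 °C; then DBU, −78 °C → 25 °C
Reagents that add atoms: bromine, BrBr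
Why: Bromine adds to the electron-rich enol ether double bond far faster than it substitutes the doubly deactivated ring A, and base-induced loss of HBr from the 1,2-dibromoethyl ether (ionisable alpha-bromide, acidified CH2Br hydrogen) is the classical bromination–dehydrobromination route to 2-bromovinyl ethers, which favours the Z isomer.

Step 5
Reactants: 8 1,5-dibromo-3-{[(Z)-2-bromoethenyl]oxy}-2-methoxybenzene
Product: 9 1,5-dibromo-3-(ethynyloxy)-2-methoxybenzene
Conditions: KOtBu, THF, −40 → 0 °C; cold pH 7 buffer; dried toluene solution used at once
Reagents that add atoms: none
Why: In the Z isomer the hydrogen on the oxygen-bearing carbon is anti to bromine, so alkoxide-induced anti E2 dehydrobromination gives the alkyne, as in the known preparation of ynamides and aryl ynol ethers from bromo-enamides and bromo enol ethers; tert-butoxide does not exchange or eliminate the aryl bromides at this temperature.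

Step 6
Reactants: 10 3-hydroxy-2H-pyran-2-one
Product: 11 2-oxo-2H-pyran-3-yl pivalate
Conditions: PivCl, Et3N, DMAP (cat.), CH2Cl2, 0 °C
Reagents that add atoms: pivaloyl chloride, CC(C)(C)C(Cl)=O
Why: O-acylation of an acidic enol with an acid chloride under nucleophilic catalysis; esters of this hydroxypyrone are known, and the bulky pivalate resists later adventitious cleavage.

Step 7
Reactants: 11 2-oxo-2H-pyran-3-yl pivalate
Product: 13 5-bromo-2-oxo-2H-pyran-3-yl pivalate, via dihydropyranone dibromide 12 (not isolated)
Conditions: Br2, CH2Cl2, 0 → 25 °C; then Et3N, 0 °C
Reagents that add atoms: bromine, BrBr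
Why: Bromination of a 2-pyrone by addition–elimination, the way the parent pyrone and its 3-bromo derivative are brominated; with C3 blocked and the enol oxygen acylated, the ring oxygen makes C5 the nucleophilic carbon, bromine adds across C5=C6, and Et3N removes H5 with loss of the labile C6 bromide to restore the pyrone with Br at C5.

Step 8
Reactants: 13 5-bromo-2-oxo-2H-pyran-3-yl pivalate; 9 1,5-dibromo-3-(ethynyloxy)-2-methoxybenzene
Product: 15 5-bromo-2-(3,5-dibromo-2-methoxyphenoxy)phenyl pivalate, via bridged lactone 14 (not isolated)
Conditions: 9 (2 equiv, slow addition), BHT (cat.), toluene, 100 °C
Reagents that add atoms: none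
Why: Proposed new method: an inverse-electron-demand Diels–Alder reaction is proposed between the electron-poor diene C3=C4–C5=C6 of 13 (lactone carbonyl, C5 bromine, only weakly donating acyloxy group) and the electron-rich triple bond of 9, the closest known reaction type being the thermal cycloaddition of 2-pyrones, among them 5-bromo- and 3,5-dibromo-2-pyrone, with enol ethers, ynamines and other alkynes, the alkyne adducts going on to arenes by decarboxylation. Bond formation should be asynchronous: the nucleophilic terminal CH carbon of 9 attacks C6, the acceptor terminus of the dienoate, and the developing dienolate closes from C3 onto the oxygen-bearing alkyne carbon. Ring B is thereby closed as a six-membered carbocycle in an intermolecular [4+2] cycloaddition that forms C3'–C2' and C6'–C1', first within the bicyclo[2.2.2]octadiene lactone 14. Extrusion of CO2 from 14 by retro-[4+2] at the reaction temperature delivers the benzene ring directly, so no separate oxidation or elimination is needed in which the aryloxy group could depart. The two bridgehead stereocentres of 14 form as a racemate and vanish on aromatisation, so no stereocentre has to be controlled. The selectivity that matters is the orientation of addition (oxygen-bearing alkyne carbon to C3 and not to C6), which the matched polarisation of ynol ether and pyrone should secure and which places Br para and the pivalate ortho to the bridge oxygen. Lacking any C–H bond beta to oxygen, 9 has no retro-ene path to a ketene of the kind that limits alkyl ynol ethers, and its self-oligomerisation is held back by adding it slowly to the hot diene solution in the presence of a radical inhibitor.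

Step 9
Reactants: 15 5-bromo-2-(3,5-dibromo-2-methoxyphenoxy)phenyl pivalate
Product: 16 5-bromo-2-(3,5-dibromo-2-methoxyphenoxy)phenol (target)
Conditions: K2CO3, MeOH, 25 °C; then aq. NH4Cl
Reagents that add atoms: none
Why: Base-mediated methanolysis of an aryl ester, driven by the good phenoxide leaving group; the diaryl ether, the methyl ether and the aryl bromides are inert to carbonate in methanol.

## Compound list

1 | 3,5-dibromosalicylaldehyde (3,5-dibromo-2-hydroxybenzaldehyde) | O=Cc1cc(Br)cc(Br)c1O | starting material
2 | 3,5-dibromo-2-methoxybenzaldehyde | O=Cc1cc(Br)cc(Br)c1OC | intermediate
3 | 3,5-dibromo-2-methoxyphenyl formate | O=COc1cc(Br)cc(Br)c1OC | intermediate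
4 | 3,5-dibromo-2-methoxyphenol | Oc1cc(Br)cc(Br)c1OC | intermediate
5 | vinyl acetate | CC(=O)OC=C | starting material
6 | 1,5-dibromo-3-(ethenyloxy)-2-methoxybenzene | C=COc1cc(Br)cc(Br)c1OC | intermediate
7 | 1,5-dibromo-3-(1,2-dibromoethoxy)-2-methoxybenzene (racemic) | BrCC(Br)Oc1cc(Br)cc(Br)c1OC | intermediate
8 | 1,5-dibromo-3-{[(Z)-2-bromoethenyl]oxy}-2-methoxybenzene | Br/C=C\Oc1cc(Br)cc(Br)c1OC | intermediate
9 | 1,5-dibromo-3-(ethynyloxy)-2-methoxybenzene | C#COc1cc(Br)cc(Br)c1OC | intermediate
10 | 3-hydroxy-2H-pyran-2-one | O=C1OC=CC=C1O | starting material
11 | 2-oxo-2H-pyran-3-yl pivalate | CC(C)(C)C(=O)OC1=CC=COC1=O | intermediate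
12 | trans-5,6-dibromo-2-oxo-5,6-dihydro-2H-pyran-3-yl pivalate (racemic, one enantiomer drawn) | CC(C)(C)C(=O)OC1=C[C@@H](Br)[C@H](Br)OC1=O | intermediate
13 | 5-bromo-2-oxo-2H-pyran-3-yl pivalate | CC(C)(C)C(=O)OC1=CC(Br)=COC1=O | intermediate
14 | 7-bromo-5-(3,5-dibromo-2-methoxyphenoxy)-3-oxo-2-oxabicyclo[2.2.2]octa-5,7-dien-4-yl pivalate (racemic; the relative configuration of the two bridgeheads is fixed by the ring system) | CC(C)(C)C(=O)OC12C=C(Br)C(OC1=O)C=C2Oc1cc(Br)cc(Br)c1OC | intermediate
15 | 5-bromo-2-(3,5-dibromo-2-methoxyphenoxy)phenyl pivalate | CC(C)(C)C(=O)Oc1cc(Br)ccc1Oc1cc(Br)cc(Br)c1OC | intermediate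
16 | 5-bromo-2-(3,5-dibromo-2-methoxyphenoxy)phenol | COc1c(Br)cc(Br)cc1Oc1ccc(Br)cc1O | target

## Step count and risks

Total step count: 9. Longest linear sequence: 7 steps (1, 2, 3, 4, 5, 8, 9). The pyrone arm is 2 steps (6, 7).

**Step 8 (key step).**
- What may go wrong: self-oligomerisation or hydration of the ynol ether may outrun the cycloaddition. The diene may be too weakly electrophilic toward an aryloxy-substituted alkyne at a temperature the alkyne survives. Partial addition in the reversed orientation cannot be excluded.
- Fallback (known chemistry, leaves the cycloaddition): it sets out from phenol 4. Nucleophilic aromatic substitution on commercial 5-bromo-2-fluorobenzaldehyde (K2CO3, DMF, 110 °C; only the fluoride ortho to the formyl group is activated) should give 5-bromo-2-(3,5-dibromo-2-methoxyphenoxy)benzaldehyde F1. Baeyer–Villiger oxidation with mCPBA should convert F1 into 5-bromo-2-(3,5-dibromo-2-methoxyphenoxy)phenyl formate F2. Methanolysis of F2 (K2CO3, MeOH) comes back to the route at the target 16.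

**Step 5.**
- What may go wrong: elimination from any E isomer carried along is slow. tert-Butoxide may add to the product alkyne. The terminal ynol ether may hydrate on work-up or oligomerise on concentration.
- Fallback: it sets out from the bromovinyl ether 8 and pyrone 13 and uses 8 itself as the two-carbon partner. Heating in toluene (110 °C, sealed tube) should give, by the same orientation of inverse-demand cycloaddition, 6,7-dibromo-5-(3,5-dibromo-2-methoxyphenoxy)-3-oxo-2-oxabicyclo[2.2.2]oct-7-en-4-yl pivalate F3. Thermal loss of CO2 leads to 3,5-dibromo-6-(3,5-dibromo-2-methoxyphenoxy)cyclohexa-1,3-dien-1-yl pivalate F4. With DBU, F4 should lose HBr (allylic bromide, a far better leaving group than aryloxide) and come back to the route at 15.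

**Step 7.**
- What may go wrong: bromine may add across C3=C4 or attack C4 or C6. Over-bromination is possible, and the enol ester may be lost to amine or bromide.
- Fallback: bromine is introduced after ring formation. It sets out from the unbrominated pyrone 11, which is heated with 9 under the conditions of step 8, at a higher temperature if the less electron-poor diene requires it. This should pass through 5-(3,5-dibromo-2-methoxyphenoxy)-3-oxo-2-oxabicyclo[2.2.2]octa-5,7-dien-4-yl pivalate F5 (not isolated) to 2-(3,5-dibromo-2-methoxyphenoxy)phenyl pivalate F6. Bromination of F6 with NBS in MeCN should occur para to the bridge oxygen, the strongest donor on the only non-deactivated ring, and comes back to the route at 15.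

**Step 3.**
- What may go wrong: transvinylation of a hindered, electron-poor phenol may be slow. The phenol may be acetylated by vinyl acetate instead, or the catalyst may insert into a C–Br bond.
- Fallback: it sets out from phenol 4. O-Alkylation with 1,2-dibromoethane (K2CO3, MeCN, reflux) should give 1,5-dibromo-3-(2-bromoethoxy)-2-methoxybenzene F7. E2 elimination with KOtBu in THF comes back to the route at vinyl ether 6.

## Further compounds

F1 | step 8 | 5-bromo-2-(3,5-dibromo-2-methoxyphenoxy)benzaldehyde | O=Cc1cc(Br)ccc1Oc1cc(Br)cc(Br)c1OC
F2 | step 8 | 5-bromo-2-(3,5-dibromo-2-methoxyphenoxy)phenyl formate | O=COc1cc(Br)ccc1Oc1cc(Br)cc(Br)c1OC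
F3 | step 5 | 6,7-dibromo-5-(3,5-dibromo-2-methoxyphenoxy)-3-oxo-2-oxabicyclo[2.2.2]oct-7-en-4-yl pivalate (racemic, mixture of endo and exo adducts) | CC(C)(C)C(=O)OC12C=C(Br)C(OC1=O)C(Br)C2Oc1cc(Br)cc(Br)c1OC
F4 | step 5 | 3,5-dibromo-6-(3,5-dibromo-2-methoxyphenoxy)cyclohexa-1,3-dien-1-yl pivalate (racemic) | CC(C)(C)C(=O)OC1=CC(Br)=CC(Br)C1Oc1cc(Br)cc(Br)c1OC
F5 | step 7 | 5-(3,5-dibromo-2-methoxyphenoxy)-3-oxo-2-oxabicyclo[2.2.2]octa-5,7-dien-4-yl pivalate (racemic) | CC(C)(C)C(=O)OC12C=CC(OC1=O)C=C2Oc1cc(Br)cc(Br)c1OC
F6 | step 7 | 2-(3,5-dibromo-2-methoxyphenoxy)phenyl pivalate | CC(C)(C)C(=O)Oc1ccccc1Oc1cc(Br)cc(Br)c1OC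
F7 | step 3 | 1,5-dibromo-3-(2-bromoethoxy)-2-methoxybenzene | BrCCOc1cc(Br)cc(Br)c1OC
A1 | alternative 1 | 1-[2-(benzyloxy)-4-bromophenoxy]propan-2-one | CC(=O)COc1ccc(Br)cc1OCc1ccccc1
A2 | alternative 1 | bromomalonaldehyde | O=CC(Br)C=O
A3 | alternative 1 | 2-[2-(benzyloxy)-4-bromophenoxy]-4-bromophenol | Oc1ccc(Br)cc1Oc1ccc(Br)cc1OCc1ccccc1
A4 | alternative 2 | dimethyl 2-(3,5-dibromo-2-methoxyphenoxy)malonate | COC(=O)C(Oc1cc(Br)cc(Br)c1OC)C(=O)OC
A5 | alternative 2 | but-3-en-2-one | CC(=O)C=C
A6 | alternative 2 | methyl 1-(3,5-dibromo-2-methoxyphenoxy)-2,4-dioxocyclohexane-1-carboxylate (racemic) | COC(=O)C1(Oc2cc(Br)cc(Br)c2OC)CCC(=O)CC1=O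
A7 | alternative 3 | 2,2'-oxydiphenol | Oc1ccccc1Oc1ccccc1O
A8 | alternative 3 | 2-(2-hydroxyphenoxy)phenyl pivalate | CC(C)(C)C(=O)Oc1ccccc1Oc1ccccc1O
A9 | alternative 3 | 5-bromo-2-(3,5-dibromo-2-hydroxyphenoxy)phenyl pivalate | CC(C)(C)C(=O)Oc1cc(Br)ccc1Oc1cc(Br)cc(Br)c1O
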